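(The readings were generated by integration on assumed constants, noise included.)

- Two reagent per substrate looks like a finished flask on paper, but that sum does not say how long the last open positions take to fill.

common to all: substrate 1.3 M

| charge | reagent | remark | time |
|---|---|---|---|
| south-west | 1.3 M | run made earlier |  |
| south-east | 2 M | run made earlier |  |
| flask | 2.60 M |  | 3.0 min |

- south-west (time / min: substrate / %, single product / %): 0.200: 35, 28; 0.333: 31, 30; 0.667: 32, 28; 1.33: 32, 25; 2.50: 27, 24
- south-east (time / min: substrate / %, single product / %): 0.200: 20, 29; 0.333: 15, 24; 0.667: 11, 20; 1.33: 10, 22; 2.50: 9, 20

(each reading ± 2 percentage points)

- a species is counted by the substrate in it: one side product counts as two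
- the earlier runs were read with a standard deviation of 2 percentage points
- steps under discussion: substrate + reagent -> single product + by-product; substrate + reagent -> other mono adduct + by-product; reagent + single product -> bis adduct + by-product; reagent + other mono adduct -> bis adduct + by-product; substrate + single product -> side product; reagent <-> dormant form

1. amount of substrate at 3.0 min, in percent of the substrate charged
2. amount of single product at 3.0 min, in percent of the substrate charged
3. amount of other mono adduct at 3.0 min, in percent of the substrate charged
4. amount of bis adduct at 3.0 min, in percent of the substrate charged

- A quick number, as asked, starts from the open share: the fraction of the two positions on each substrate still without reagent, read as substrate plus the single product divided by two, with the unread other mono adduct taken as filled.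
- The south-east run reads an open share of 21.0 % at 0.667 min, and its charge cannot fill the last 23.1 %, so its plateau reads as a reagent stall.
- Earlier, at 0.200 min, that run reads an open share of 34.5 % with 14.8 % of its reagent left, a rough reading given the scatter.
- One second-order constant for both positions turns this into the filling time, the time in which a balanced charge of this flask's strength takes its open share to half: 0.0548 min.
- The flask is balanced, so reagent and open positions fall together as equal shares, and the open share goes as one over one plus the filling times elapsed.
- Its 3.0 min holds 54.7 filling times, which leaves 1.79 % open.
- The reckoning here, with the open positions placed on mono adducts, gives 3.58 % of these and 96.4 % bis adduct.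
- The forecast differs: 1.5 % substrate, 7 % single product, 1 % other mono adduct and 88 % bis adduct, less bis adduct than this reckoning, and it adds that “A dormant reagent reservoir could leave somewhat more intermediates”.

- The flask gives 0.369 % substrate, 3.35 % single product, 0.280 % other mono adduct and 95.3 % bis adduct, an open share of 2.18 % against the 1.79 % reckoned.

    substrate + reagent → single product + by-product (k = 0.100 M⁻¹ s⁻¹)
    substrate + reagent → other mono adduct + by-product (k = 0.0540 M⁻¹ s⁻¹)
    reagent + single product → bis adduct + by-product (k = 0.110 M⁻¹ s⁻¹)
    reagent + other mono adduct → bis adduct + by-product (k = 0.220 M⁻¹ s⁻¹)
    substrate + single product → side product (k = 0.00230 M⁻¹ s⁻¹)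
    reagent ⇌ dormant form (K = 0.200, k = 0.00510 s⁻¹)

- The neighbouring flask, the same flask but with 0.33 M of substrate, holds at 3.00 min 62.2 % of its reagent free and 0.322 M as dormant form, so its open positions are reckoned to decay in a pseudo-first-order way. With the same filling time 0.0548 min and that free share, their half-life is 0.0610 min, and 3.0 min holds 49.2 of these. That neighbour shows 0 % substrate, 0 % single product and 99.9 % bis adduct.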